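The route rests on disconnecting ring A of the benzodioxane at two bonds that palladium can forge from halides of unequal reactivity: C7–Cα (to the ring B styryl arm) and C8a–O1. Because neither bond involves the stereocentres C2 (bearing ring C) or C3 (bearing ring D), one palladium charge can first run a Heck coupling at the C7 iodide and then close the dioxane ring by aryl etherification at the C8a bromide, with retention. The precursor is threo alcohol 10, R at both C2 and C3, whose C3 oxygen carries a 2-bromo-4-iodophenyl group. It comes from dynamic kinetic transfer hydrogenation of a racemic α-aryloxy ketone. Six MOM ethers mask the phenols until the last step.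

Key step: step 9

Numbering: O1, C2 (ring C, 3,5-dioxygenated phenyl), C3 (ring D, catechol), O4, ring A C4a to C8a, ring B on the styryl arm at C7. In the open-chain compounds the carbinol carbon (ethane C1) becomes C2 and the ether carbon (ethane C2) becomes C3.

Assumption: the facial sense and the threo preference of the transfer hydrogenation are taken from the behaviour of benzoin-type ketones with the same catalyst family, so the (S,S) ligand is chosen.

Step 1
Reactants: 1 3,5-dihydroxyacetophenone
Product: 2 3,5-bis(methoxymethoxy)acetophenone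
Conditions: MOMCl, i-Pr2NEt, CH2Cl2, 0 °C to rt
Reagents that add atoms: chloromethyl methyl ether, COCCl
Why: Williamson-type O-alkylation of both phenols with the reactive α-chloro ether under amine base should give the bis-MOM ether, which withstands the strong bases, palladium catalysis and hydride transfer used later.

Step 2
Reactants: 3 4-bromocatechol
Product: 4 4-bromo-1,2-bis(methoxymethoxy)benzene
Conditions: MOMCl, i-Pr2NEt, CH2Cl2, 0 °C to rt
Reagents that add atoms: chloromethyl methyl ether, COCCl
Why: The same phenol O-alkylation (MOM ether formation) masks both catechol hydroxyls so that the aryl bromide can act as the electrophile in the enolate arylation.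

Step 3
Reactants: 2 3,5-bis(methoxymethoxy)acetophenone; 4 4-bromo-1,2-bis(methoxymethoxy)benzene
Product: 5 1-[3,5-bis(methoxymethoxy)phenyl]-2-[3,4-bis(methoxymethoxy)phenyl]ethan-1-one
Conditions: Pd(OAc)2 (2 mol%), Xantphos (3 mol%), NaOtBu, toluene, 80 °C (slight excess of 2)
Reagents that add atoms: none
Why: Palladium-catalysed α-arylation of a methyl ketone enolate (Buchwald–Hartwig type: oxidative addition of 4, enolate binding, C–C reductive elimination) should give the benzyl aryl ketone, the wide-bite-angle ligand and the excess of ketone favouring monoarylation.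

Step 4
Reactants: 5 1-[3,5-bis(methoxymethoxy)phenyl]-2-[3,4-bis(methoxymethoxy)phenyl]ethan-1-one
Product: 7 racemic 2-bromo-1-[3,5-bis(methoxymethoxy)phenyl]-2-[3,4-bis(methoxymethoxy)phenyl]ethan-1-one, via trimethylsilyl enol ether 6 (not isolated)
Conditions: LiN(SiMe3)2, Me3SiCl, THF, −78 °C; then NBS, −78 to 0 °C
Reagents that add atoms: N-bromosuccinimide, O=C1CCC(=O)N1Br (bromine); chlorotrimethylsilane, C[Si](C)(C)Cl, supplies the silyl group of intermediate 6 only
Why: Silyl enol ether formation at the only enolisable position followed by electrophilic bromination with NBS should place bromine on the α-carbon under neutral conditions, so the electron-rich rings are not brominated and no HBr reaches the MOM acetals; the new centre is racemic by design.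

Step 5
Reactants: 7 racemic 2-bromo-1-[3,5-bis(methoxymethoxy)phenyl]-2-[3,4-bis(methoxymethoxy)phenyl]ethan-1-one; 8 2-bromo-4-iodophenol
Product: 9 racemic 2-(2-bromo-4-iodophenoxy)-1-[3,5-bis(methoxymethoxy)phenyl]-2-[3,4-bis(methoxymethoxy)phenyl]ethan-1-one
Conditions: K2CO3, acetone, rt
Reagents that add atoms: none
Why: Williamson-type SN2 displacement of the activated benzylic α-keto bromide by the phenoxide of 8 under mild carbonate base should give the aryl ether; the racemic centre is resolved dynamically in the next step.

Step 6
Reactants: 9 racemic 2-(2-bromo-4-iodophenoxy)-1-[3,5-bis(methoxymethoxy)phenyl]-2-[3,4-bis(methoxymethoxy)phenyl]ethan-1-one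
Product: 10 (1R,2R)-2-(2-bromo-4-iodophenoxy)-1-[3,5-bis(methoxymethoxy)phenyl]-2-[3,4-bis(methoxymethoxy)phenyl]ethan-1-ol (threo)
Conditions: RuCl[(S,S)-TsDPEN](p-cymene) (2 mol%), HCO2H/Et3N (3:2), DMF, 40 °C
Reagents that add atoms: none
Why: Noyori–Ikariya asymmetric transfer hydrogenation with dynamic kinetic resolution: the proton on the ether carbon, flanked by carbonyl, aryl and aryloxy groups, should exchange quickly under Et3N, the (S,S) catalyst delivers hydride to the carbonyl face that gives the R carbinol (C2), and the Felkin-type preference for the aryloxy group anti to the incoming hydride, as in the reduction of benzoin to (R,R)-hydrobenzoin, selects the ketone enantiomer leading to the R ether centre (C3).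

Step 7
Reactants: 11 3,5-dihydroxybenzaldehyde
Product: 12 3,5-bis(methoxymethoxy)benzaldehyde
Conditions: MOMCl, i-Pr2NEt, CH2Cl2, 0 °C to rt
Reagents that add atoms: chloromethyl methyl ether, COCCl
Why: Phenol O-alkylation (MOM ether formation) as in step 1 should protect both hydroxyls without touching the aldehyde.

Step 8
Reactants: 12 3,5-bis(methoxymethoxy)benzaldehyde
Product: 13 3,5-bis(methoxymethoxy)styrene
Conditions: Ph3PCH3Br, KOtBu, THF, 0 °C to rt
Reagents that add atoms: methyltriphenylphosphonium bromide, C[P+](c1ccccc1)(c1ccccc1)c1ccccc1.[Br-]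
Why: Wittig methylenation of the aromatic aldehyde with the unstabilised ylide should give the terminal styrene, with no stereochemical issue.

Step 9
Reactants: 10 (1R,2R)-2-(2-bromo-4-iodophenoxy)-1-[3,5-bis(methoxymethoxy)phenyl]-2-[3,4-bis(methoxymethoxy)phenyl]ethan-1-ol; 13 3,5-bis(methoxymethoxy)styrene
Product: 15 hexa-MOM maackin, (2R,3R)-2-[3,5-bis(methoxymethoxy)phenyl]-3-[3,4-bis(methoxymethoxy)phenyl]-7-[(E)-2-[3,5-bis(methoxymethoxy)phenyl]ethenyl]-2,3-dihydro-1,4-benzodioxine, via bromostilbene alcohol 14 (not isolated)
Conditions: Pd(OAc)2 (5 mol%), 2-(di-tert-butylphosphino)-1,1'-binaphthyl (7 mol%), Cs2CO3 (3 equiv), 13 (1.05 equiv), degassed 1,4-dioxane, 60 °C; then 100 °C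
Reagents that add atoms: none
Why: Zerovalent palladium, formed from Pd(OAc)2 and the phosphine, should insert first into the weak C7–iodine bond of 10, and syn carbopalladation of styrene 13 followed by syn β-hydride elimination (Mizoroki–Heck reaction) gives E-stilbene 14 with the C8a–bromine bond intact. On warming, insertion into the C8a–bromine bond, exchange of bromide on divalent palladium for the cesium C2-alkoxide, and C–O reductive elimination from the resulting seven-membered aryl(alkoxo)palladium chelate close the six-membered dioxane ring through the O1–C8a bond. This is an intramolecular Buchwald–Hartwig aryl etherification, a type known for 1,4-benzodioxanes from secondary alcohols, so each event is of a known kind and only their sequencing in one flask is untried on this substrate. No stereocentre is made and none is touched, because the C2–O1 and C3–O4 bonds stay intact, so the trans (2R,3R) arrangement follows directly from the threo alcohol. The step needs site selectivity between the two halides, secured by the large rate gap between aryl iodide and aryl bromide insertion and by using about one equivalent of 13, and it needs reductive elimination to outrun β-hydride elimination of the benzylic alkoxide, which the bulky electron-rich di-tert-butylphosphine promotes. If some molecules cyclise before the Heck event, the aryl iodide they retain still couples with 13, so both orders converge on 15.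

Step 10
Reactants: 15 hexa-MOM maackin
Product: 16 maackin, (2R,3R)-2-(3,5-dihydroxyphenyl)-3-(3,4-dihydroxyphenyl)-7-[(E)-2-(3,5-dihydroxyphenyl)ethenyl]-2,3-dihydro-1,4-benzodioxine
Conditions: 3 M aq. HCl, MeOH/THF, 45 °C, argon
Reagents that add atoms: none
Why: Acid-catalysed acetal methanolysis (MOM ether cleavage) should release the six phenols as dimethoxymethane, while the aryl alkyl ether bonds of the dioxane and the E-stilbene are inert to dilute acid at this temperature, so C2 and C3 are untouched.

Compound list
1 | 3,5-dihydroxyacetophenone | CC(=O)c1cc(O)cc(O)c1 | starting material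
2 | 3,5-bis(methoxymethoxy)acetophenone | CC(=O)c1cc(OCOC)cc(OCOC)c1 | intermediate
3 | 4-bromocatechol | Oc1ccc(Br)cc1O | starting material
4 | 4-bromo-1,2-bis(methoxymethoxy)benzene | COCOc1ccc(Br)cc1OCOC | intermediate
5 | 1-[3,5-bis(methoxymethoxy)phenyl]-2-[3,4-bis(methoxymethoxy)phenyl]ethan-1-one | O=C(Cc1ccc(OCOC)c(OCOC)c1)c1cc(OCOC)cc(OCOC)c1 | intermediate
6 | (Z)-trimethylsilyl enol ether of 5 (not isolated) | C[Si](C)(C)O/C(=C\c1ccc(OCOC)c(OCOC)c1)c1cc(OCOC)cc(OCOC)c1 | intermediate
7 | racemic 2-bromo-1-[3,5-bis(methoxymethoxy)phenyl]-2-[3,4-bis(methoxymethoxy)phenyl]ethan-1-one | O=C(C(Br)c1ccc(OCOC)c(OCOC)c1)c1cc(OCOC)cc(OCOC)c1 | intermediate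
8 | 2-bromo-4-iodophenol | Oc1ccc(I)cc1Br | starting material
9 | racemic 2-(2-bromo-4-iodophenoxy)-1-[3,5-bis(methoxymethoxy)phenyl]-2-[3,4-bis(methoxymethoxy)phenyl]ethan-1-one | O=C(C(Oc1ccc(I)cc1Br)c1ccc(OCOC)c(OCOC)c1)c1cc(OCOC)cc(OCOC)c1 | intermediate
10 | (1R,2R)-2-(2-bromo-4-iodophenoxy)-1-[3,5-bis(methoxymethoxy)phenyl]-2-[3,4-bis(methoxymethoxy)phenyl]ethan-1-ol (threo) | O[C@H](c1cc(OCOC)cc(OCOC)c1)[C@@H](c1ccc(OCOC)c(OCOC)c1)Oc1ccc(I)cc1Br | intermediate
11 | 3,5-dihydroxybenzaldehyde | O=Cc1cc(O)cc(O)c1 | starting material
12 | 3,5-bis(methoxymethoxy)benzaldehyde | O=Cc1cc(OCOC)cc(OCOC)c1 | intermediate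
13 | 3,5-bis(methoxymethoxy)styrene | C=Cc1cc(OCOC)cc(OCOC)c1 | intermediate
14 | (1R,2R)-2-{2-bromo-4-[(E)-2-[3,5-bis(methoxymethoxy)phenyl]ethenyl]phenoxy}-1-[3,5-bis(methoxymethoxy)phenyl]-2-[3,4-bis(methoxymethoxy)phenyl]ethan-1-ol (not isolated) | O[C@H](c1cc(OCOC)cc(OCOC)c1)[C@@H](c1ccc(OCOC)c(OCOC)c1)Oc1ccc(/C=C/c2cc(OCOC)cc(OCOC)c2)cc1Br | intermediate
15 | hexa-MOM maackin, (2R,3R)-trans | COCOc1cc(OCOC)cc(/C=C/c2ccc3c(c2)O[C@H](c2cc(OCOC)cc(OCOC)c2)[C@@H](c2ccc(OCOC)c(OCOC)c2)O3)c1 | intermediate
16 | maackin, (2R,3R)-trans | Oc1cc(O)cc(/C=C/c2ccc3c(c2)O[C@H](c2cc(O)cc(O)c2)[C@@H](c2ccc(O)c(O)c2)O3)c1 | target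

Total step count: 10. Longest linear sequence: 7 steps (steps 1, 3, 4, 5, 6, 9, 10, from 3,5-dihydroxyacetophenone).

Steps most likely to fail

Step 9. The one-flask sequence may break down in three ways: the benzylic alkoxide on palladium may undergo β-hydride elimination (oxidation of the carbinol with loss of halide), a second Heck coupling may occur at the bromide, or the catalyst may decay before the ring closure. The fallback separates the two bond formations and hands the ring closure to copper. It sets out from 10 and 13 and comes back at 15. A phosphine-free Heck coupling (Pd(OAc)2, n-Bu4NCl, NaHCO3, DMF, 60 °C), which does not touch the aryl bromide, should give bromostilbene alcohol 14, now isolated. An intramolecular Ullmann-type etherification (CuI, 3,4,7,8-tetramethyl-1,10-phenanthroline, Cs2CO3, toluene, 110 °C) should then form the O1–C8a bond with retention at C2, a copper alkoxide being far less prone to β-hydride elimination. No compound outside the list arises (F0).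

Step 6. Diastereocontrol at C3 may be poor if racemisation of the ether carbon is slower than reduction, or if catalyst and substrate preferences do not reinforce each other, while C2 stays under catalyst control. The fallback replaces kinetic control at C3 by thermodynamic control at the end. It sets out from 9 and comes back at 16. The reduction of step 6 then also delivers the (1R,2S)-erythro alcohol F1, which is taken, alone or together with 10, through the conditions of step 9. This should give the erythro bromostilbene alcohol F2 (not isolated) and then cis-hexa-MOM maackin F3, which is deprotected as in step 10 to cis-maackin F4. K2CO3 in degassed DMF at 60 °C should then ionise the para-hydroxyl of ring D, open the C3–O4 bond to a para-quinone methide, and reclose it by oxa-Michael addition to the more stable trans isomer 16. C2 carries no para-hydroxyaryl group and cannot epimerise, so the enantiomeric purity set by the catalyst is kept.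

Step 4. Bromination may go astray by double bromination, attack on the electron-rich rings, or acid-promoted loss of MOM groups. The fallback avoids the bromide altogether and sets out from 5 and comes back at 9. Regitz diazo transfer (4-acetamidobenzenesulfonyl azide, DBU, MeCN, 0 °C to rt) should give the α-diazo ketone F5. Rh2(OAc)4-catalysed O–H insertion of the derived carbene into phenol 8 (CH2Cl2, rt) should then give aryl ether 9 directly.

Further compounds
F0 | step 9 | none | none
F1 | step 6 | (1R,2S)-2-(2-bromo-4-iodophenoxy)-1-[3,5-bis(methoxymethoxy)phenyl]-2-[3,4-bis(methoxymethoxy)phenyl]ethan-1-ol (erythro) | O[C@H](c1cc(OCOC)cc(OCOC)c1)[C@H](c1ccc(OCOC)c(OCOC)c1)Oc1ccc(I)cc1Br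
F2 | step 6 | (1R,2S)-2-{2-bromo-4-[(E)-2-[3,5-bis(methoxymethoxy)phenyl]ethenyl]phenoxy}-1-[3,5-bis(methoxymethoxy)phenyl]-2-[3,4-bis(methoxymethoxy)phenyl]ethan-1-ol (erythro, not isolated) | O[C@H](c1cc(OCOC)cc(OCOC)c1)[C@H](c1ccc(OCOC)c(OCOC)c1)Oc1ccc(/C=C/c2cc(OCOC)cc(OCOC)c2)cc1Br
F3 | step 6 | cis-hexa-MOM maackin, (2R,3S) | COCOc1cc(OCOC)cc(/C=C/c2ccc3c(c2)O[C@H](c2cc(OCOC)cc(OCOC)c2)[C@H](c2ccc(OCOC)c(OCOC)c2)O3)c1
F4 | step 6 | cis-maackin, (2R,3S) | Oc1cc(O)cc(/C=C/c2ccc3c(c2)O[C@H](c2cc(O)cc(O)c2)[C@H](c2ccc(O)c(O)c2)O3)c1
F5 | step 4 | 2-diazo-1-[3,5-bis(methoxymethoxy)phenyl]-2-[3,4-bis(methoxymethoxy)phenyl]ethan-1-one | O=C(C(=[N+]=[N-])c1ccc(OCOC)c(OCOC)c1)c1cc(OCOC)cc(OCOC)c1
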